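The question is where the left-handed product of theta stands at 10 h, and which remedy then adds the most.

| flask | left-handed substrate | right-handed substrate | reagent | free catalyst | impurity | temperature | remark | time |
|---|---|---|---|---|---|---|---|---|
| theta | 0.056 M | 0.056 M | 0.168 M | 0.11 mM | 20 µM | 60 °C | the very flask that is asked about, followed so far |  |
| alpha | 0.056 M | 0.056 M | 0.168 M | 0.11 mM | 40 µM | 55 °C | run made earlier |  |
| flask | 0.056 M | 0.056 M | 0.168 M | 0.11 mM | 20 µM | 60 °C |  | 10 h |

theta run (percent of the left-handed substrate and right-handed substrate together charged)

| time / h | left-handed product / % | left-handed substrate / % |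
|---|---|---|
| 1.00 | 17.8 | 32.0 |
| 2.00 | 19.3 | 32.4 |
| 3.00 | 18.3 | 29.0 |
| 4.00 | 19.1 | 30.6 |
| 5.00 | 17.6 | 30.5 |
| 6.00 | 17.4 | 30.0 |

alpha run (percent of the left-handed substrate and right-handed substrate together charged)

| time / min | left-handed product / % | left-handed substrate / % |
|---|---|---|
| 8.00 | 7.1 | 41.6 |
| 15.0 | 10.5 | 38.7 |
| 25.0 | 11.6 | 36.0 |
| 30.0 | 14.1 | 38.2 |
| 40.0 | 13.8 | 37.1 |
| 50.0 | 13.4 | 35.4 |

(each reading ± 1 percentage point)

- left-handed product, in percent of the left-handed substrate and right-handed substrate together first charged, at 10 h
- the remedy with the largest gain of left-handed product, or "none" below 2 percentage points (Friday's / Wednesday's / Saturday's / Tuesday's / Sunday's / none)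
- left-handed product present, with what was taken out counted in, in percent of the left-handed substrate and right-handed substrate together first charged, after Wednesday's
- left-handed product present, with what was taken out counted in, in percent of the left-handed substrate and right-handed substrate together first charged, after Tuesday's

- Friday's: at 10 h add reagent, 100% of the amount charged, then wait 5.0 h
- Wednesday's: at 10 h add free catalyst, 100% of the amount charged, then wait 5.0 h
- Saturday's: at 10 h raise the temperature by 25 K, then wait 5.0 h
- Tuesday's: change nothing and wait 5.0 h more
- Sunday's: at 10 h take out 90% of the left-handed product then present, then wait 5.0 h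

- free catalyst is single-handed; left-handed substrate and right-handed substrate are mirror images of each other, charged as a racemate, each of them at the stated concentration
- left-handed product taken out counts as made
- what was read earlier has a scatter of 1 percentage point, one standard deviation
- additions bring no volume worth counting

Theta reads flat from its first reading: left-handed substrate averages 30.8% and left-handed product 18.3%, with a scatter of 1 percentage point. Substrate remains, yet the readings do not move, so my first guess is dead catalyst, with the impurity as suspect. If one impurity takes one catalyst, it can reach 18.2% of the catalyst in theta. I call this the poison share, impurity charge over catalyst charge; in alpha it is 36.4%. So 81.8% of the catalyst in theta should outlast the impurity, and the stall needs another cause.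

The objection is that reagent is a weak suspect too. At one reagent per product, the product in theta holds 12.2% of the reagent charge, so a path I cannot see has to take the other 87.8% if lack of reagent is to stall theta. But catalyst lost beyond the poison share needs an unseen path too. Logarithms offer a test: for a pseudo-first-order substrate, the logarithm of charge over plateau counts the work done. Read off the scattered plateaus, it is 0.486 in theta and 0.310 in alpha, lower where the poison share is larger. Alpha also ran cooler, at 55 °C, so this separates nothing. As a judgement, I commit to lost reagent. Fresh catalyst then adds nothing, while a second dose of reagent repeats the same logarithm on the remaining substrate, for 12 points. My choice is Friday's, and here I differ from the forecast.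

The forecast gives 18.7% now, 18.7% after Tuesday's and 29% after Wednesday's, and chooses Wednesday's: “So fresh catalyst should give another similar burst”.

The flask gives 19.0% now, 19.0% after Tuesday's and 19.0% after Wednesday's. The best remedy is Friday's, with a gain of 13 points.

    reagent + free catalyst + left-handed substrate → free catalyst + left-handed product (k = 6000 /M²/min, Ea = 43.0 kJ/mol)
    reagent + free catalyst + right-handed substrate → free catalyst + right-handed product (k = 320 /M²/min, Ea = 48.0 kJ/mol)
    free catalyst + impurity → spent catalyst (k = 2.40 × 10⁵ /M/min, Ea = 32.0 kJ/mol)
    2 reagent → homo dimer (k = 1.90 /M/min, Ea = 49.0 kJ/mol)
    (constants at 60 °C)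

By 1.00 h the impurity in the flask stood at 0% of its charge and spent catalyst at 18.2% of the catalyst charged, the poison share of 18.2%, while reagent had fallen to 1.19% of its charge, with 99.8% of the turnover to homo dimer up to 10.0 h done. At 10.0 h reagent, the limiting reagent of the flask, stood at 0% of its charge, beside free catalyst at 81.8% of the catalyst charged and left-handed substrate at 31.0% of both substrates charged. The neighbour charged with 5.0 × 10⁻⁵ M of impurity has a poison share of 45.5%, and it ended with 45.5% spent catalyst and 14.8% left-handed product.

Readings and results come from a simulation on assumed constants, and the scatter is random.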